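1. Take the ratio of what the solid has been seen to pass into solution, carried over the asked time, to what was charged: at a ratio of one the charge is just used up at the end of that time if that rate holds, and below one the ratio is a floor on what the solid can supply, not a cap on the product share.

| flask | solid substrate | free catalyst | temperature | remark | time |
|---|---|---|---|---|---|
| elm | 0.050 M | 0.15 mM | 15 °C | run made earlier |  |
| birch | 0.050 M | 1.6 mM | 40 °C | run made earlier |  |
| oak | 0.073 M | 0.25 mM | 15 °C | run made earlier |  |
| east | 0.050 M | 0.40 mM | 60 °C |  | 12 min |
| north | 0.10 M | 0.25 mM | 20 °C |  | 12 min |
| north-west | 0.050 M | 1.0 mM | 30 °C |  | 12 min |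
| north-east | 0.050 M | 0.25 mM | 60 °C |  | 12 min |
| west | 0.050 M | 0.12 mM | 60 °C |  | 12 min |

| run | time / min | product / % | solid substrate / % |
|---|---|---|---|
| elm | 4.00 | 0.1 | 94.8 |
| elm | 12.0 | 0.9 | 93.5 |
| elm | 25.0 | 2.3 | 91.9 |
| elm | 40.0 | 3.5 | 91.1 |
| elm | 50.0 | 3.9 | 89.9 |
| elm | 60.0 | 4.8 | 88.6 |
| elm | 80.0 | 7.1 | 87.3 |
| birch | 4.00 | 22.8 | 76.2 |
| birch | 6.00 | 34.2 | 63.6 |
| birch | 10.0 | 58.3 | 38.8 |
| birch | 15.0 | 87.9 | 10.0 |
| birch | 20.0 | 100.5 | 0.4 |
| oak | 15.0 | 1.2 | 95.0 |
| oak | 30.0 | 2.4 | 92.4 |
| oak | 50.0 | 5.1 | 91.2 |
| oak | 60.0 | 5.9 | 90.3 |
| oak | 80.0 | 8.3 | 88.3 |

(readings scatter by 0.5 percentage points)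

- solid, in amounts per volume of the solution: solid substrate
- at the start none of the solid substrate is in solution
- what has only dissolved of solid substrate counts as not reacted

- ranking by amount of product, in percent of the solid substrate charged, from high to low, at 12 min (east / north / north-west / north-east / west)
- the amount of product, in percent of the solid substrate charged of the flask you put first, at 12 min
- the amount of product, in percent of the solid substrate charged of the flask you put last, at 12 min

2. First extreme, endless catalyst, where dissolving is the rate-limiting step. The birch run's product climbs straight while its solid falls from 76.2% to 10.0%, so its solid supplied at least 2.96 mM/min; that is a floor on the feed and not the feed, for a straight line says only that the rate does not follow the amount of solid, and the catalyst in birch may hold it back too. For east, if the solid feeds no slower at 60 °C than at 40 °C, that rate over 12 min against 0.050 M gives 71.0%, the feed share: the rate seen in birch times time, over the charge.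

3. Second extreme, endless solid, where the catalyst sets the pace. The elm run gives 0.291 /min per catalyst at 15 °C, and the birch run at least 1.85 /min at 40 °C. Carrying that climb on to 60 °C gives 8.12 /min, so east could make 78.0% of its charge.

4. The two stages run in series, so you should expect east below the lesser of the two true extremes, but both figures here are floors of those extremes, so neither bounds east from above. My own reckoning, a judgement and no bound, is about 71.0% for east, the birch rate carried over as it stands, and I put east first because it holds more catalyst than the other flasks at 60 °C.

5. The forecast said east > north-east > north-west > west > north, with 62% and 1%, on the ground that “So the solution stays saturated and the rate is zero order in substrate.”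

6. The flask gives east > north-east > west > north-west > north, with 71.2% for east and 1.49% for north. In east, [starting material] stands at 0.836 mM at 12.0 min, below its saturation value of 2.7 mM. East's product lies close to the feed share, 71.0%, while the dissolving step at its fastest, 4.37 mM/min, stands above the birch rate, so the feed share was a floor on the feed, as taken.

    starting material + free catalyst → catalyst intermediate A (k = 170 /M/s, Ea = 56.0 kJ/mol)
    catalyst intermediate A → catalyst intermediate B (k = 230 /s, Ea = 55.0 kJ/mol)
    catalyst intermediate B → free catalyst + product (k = 1.10 /s, Ea = 90.0 kJ/mol)
    solid substrate ⇌ starting material, rate k4*(cs4 - [starting material]) while solid is left; crystals form when [starting material] > cs4 (solubility = 2.70 mM, k = 0.0270 /s)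
    (constants at 60 °C)

7. Now charge east with 0.030 M of solid instead. The feed share passes one, at 118%, so at the birch rate the solid should be used up after about 10.1 min. Computed, that flask holds >99.9% product with 0% of its charge remaining.

All runs are simulated from invented constants; scatter was added.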